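Per cent of the free monomer charged is the unit I count in.

free monomer 0.051 M; protic impurity 0.0102 M; initiator 2.5 mM; time 8.0 min

    free monomer → uncatalysed product (k1 = 5.0 × 10⁻⁴ /s)
    free monomer + living end → monomer in chains + living end, rate k2*[living end]*[free monomer] (k2 = 3.7 /M/s)
    free monomer + initiator → living end + monomer in chains (k3 = 3.3 /M/s)
    monomer in chains + living end → free monomer + living end, rate k4*[living end] as long as [monomer in chains] is above zero (k4 = 0.014 /s)
    protic impurity + free monomer → quenched substrate (k5 = 6.5 /M/s)

- the average divides the monomer in chains by the number of chains begun, living and dead together
- run time (flask): 8.0 min

- average number of monomer units in a chain (chains begun, living or dead) at 8.0 min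
- part of the free monomer that has reacted at 8.0 min

I build this flask up one process at a time. First comes chain growth by itself, with living ends at the initiator's charge. This first picture has free monomer decaying in a pseudo-first-order way, with a half-life of 1.25 min, and puts it at 1.18% at 8.0 min.

Now I add the return of monomer from chains. Per living end it runs at a fixed rate, so growth and return balance at 7.42%, not at zero. The uncatalysed step is slower than growth, yet it lowers that level a little. I call the result the floor, 7.04%: the fraction of the charge at which return equals growth plus uncatalysed loss. Free monomer nears it with a relaxation time of 103 s.

The other end of the run is quick. At full monomer, impurity and initiator have characteristic times of 3.02 s and 5.94 s, far shorter than the relaxation time. So I book both at the start and join the two ends: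

quenched substrate = 20.0%; first units in chains = 4.90%

free monomer at the start of the relaxation = 75.1%

free monomer at the asked time = floor + (start − floor) × exp(−time / relaxation time) = 7.67%

uncatalysed product, integrated along that curve = 5.15%

What remains is in chains, so I commit to a chain length of 13.7 and a conversion of 92.3%.

The forecast gives 13.6 and 92.3%, holding that “free monomer relaxes with a time constant” towards a floor.

The simulation gives 13.6 and 92.3%. At 8.00 min this flask makes monomer in chains 1.04 times as fast as it takes it back, each step net, against 4.32 at 1.82 min; free monomer stands at 7.71%, above the floor, and reads 7.04% at 80.0 min. In the neighbour flask charged with 0.013 M of free monomer, the floor becomes 27.6% of that charge, and subtracting the impurity's charge leaves 21.5%, less than that floor; in that flask, monomer in chains reads 0.0552% and the chain length 0.00292.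

The constants used here were set for the occasion, and the outcome is calculated.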